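**Retrosynthetic overview**

1. Halimane numbering: ring A = C1–C5 and C10 (C1=C10), ring B = C5–C10, C18 = ester carbon on C4, C17 and C20 = methyls on C8 and C9, side chain C11–C16. The 13,14-epoxide comes from a Sharpless epoxidation and the C12–C13 bond from a Negishi coupling.
2. Ring B is closed last through the C6–C7 bond. A C6 acetic acid arm, as its N-acyloxyphthalimide, loses CO2, and the C6 radical closes 6-endo onto the C7=C8 isopropenyl group on C9; hydrogen-atom transfer then sets C8.
3. Enabling feature: C7=C8 is a 1,1-disubstituted alkene whose inner carbon C8 sits on the quaternary C9. The C6 radical can therefore only bond to the terminal C7 (six-membered ring B), and the ring B radical at C8 is reduced opposite the axial C20 methyl.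
4. The arm (C5–C6 bond) and the C1=C10 alkene come from one Johnson–Claisen rearrangement from the C1 oxygen. The quaternary C9 comes from an intramolecular Heck reaction through a temporary C1–O–C8 tiglate tether, whose lactone is later opened (MeLi, Wittig) to the isopropenyl group.
5. Ring A (C4) comes from an enantioselective Diels–Alder reaction and C1 from a CBS reduction. Order of ring formation: ring A, temporary γ-lactone, ring B.

Key step: step 15

Remark on the chemistry: in step 1 the salen enantiomer is taken as the one that gives (S)-4; if the sense of induction is the opposite, the antipodal ligand is used.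

**Route**

Step 1
Reactants: 1 (E)-1-(dimethylamino)-3-(tert-butyldimethylsilyloxy)buta-1,3-diene; 2 methacrolein
Product: 4 (S)-1-methyl-4-oxocyclohex-2-ene-1-carbaldehyde, via amino silyl enol ether cycloadduct 3 (not isolated)
Conditions: [Cr(salen)]SbF6 (5 mol %; salen = N,N'-bis(3,5-di-tert-butylsalicylidene)cyclohexane-1,2-diamine dianion, trivalent chromium), 4 Å MS, CH2Cl2, −40 °C; then 1 M HCl, THF, 0 °C
Reagents that add atoms: none
Why: Catalytic enantioselective Diels–Alder reaction of a 1-amino-3-siloxydiene with an α-substituted acrolein; the chiral Lewis acid binds the aldehyde and shields one face so that the quaternary C4 should form as S, the amino and siloxy groups fix the regiochemistry, and acid then hydrolyses the silyl enol ether and eliminates dimethylamine to the enone.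

Step 2
Reactants: 4 (S)-1-methyl-4-oxocyclohex-2-ene-1-carbaldehyde
Product: 5 (S)-1-methyl-4-oxocyclohex-2-ene-1-carboxylic acid
Conditions: NaClO2, NaH2PO4, 2-methyl-2-butene, t-BuOH/H2O, 0 °C to rt
Reagents that add atoms: sodium chlorite, [Na+].[O-]Cl=O
Why: Pinnick oxidation of an aldehyde without α-hydrogen; the enone is inert to chlorite and the stereocentre cannot epimerize.

Step 3
Reactants: 5 (S)-1-methyl-4-oxocyclohex-2-ene-1-carboxylic acid
Product: 6 methyl (S)-1-methyl-4-oxocyclohex-2-ene-1-carboxylate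
Conditions: MeI, K2CO3, DMF, rt
Reagents that add atoms: iodomethane, CI
Why: O-alkylation (SN2) of the carboxylate, which avoids acid or alkoxide contact with the enone; no stereocentre is touched.

Step 4
Reactants: 6 methyl (S)-1-methyl-4-oxocyclohex-2-ene-1-carboxylate
Product: 7 methyl (S)-3-iodo-1-methyl-4-oxocyclohex-2-ene-1-carboxylate
Conditions: I2, pyridine, CH2Cl2, 0 °C to rt
Reagents that add atoms: iodine, II
Why: α-Iodination of a cyclic enone by conjugate addition of pyridine, iodination of the enolate and elimination (as known for 4,4-disubstituted cyclohexenones); it places the halide on C10.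

Step 5
Reactants: 7 methyl (S)-3-iodo-1-methyl-4-oxocyclohex-2-ene-1-carboxylate
Product: 8 methyl (1S,4R)-4-hydroxy-3-iodo-1-methylcyclohex-2-ene-1-carboxylate
Conditions: (S)-2-methyl-CBS-oxazaborolidine (20 mol %), BH3·SMe2, THF, −20 °C; MeOH quench
Reagents that add atoms: none
Why: Corey–Bakshi–Shibata reduction; the iodoalkene acts as the large group, so the catalyst and not the remote C4 centre should set the carbinol carbon (C1 of the skeleton) as R, with the oxygen cis to the ester, while the ester is not reduced.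

Step 6
Reactants: 8 methyl (1S,4R)-4-hydroxy-3-iodo-1-methylcyclohex-2-ene-1-carboxylate; 9 tigloyl chloride
Product: 10 methyl (1S,4R)-3-iodo-1-methyl-4-(tigloyloxy)cyclohex-2-ene-1-carboxylate
Conditions: pyridine, DMAP (cat.), CH2Cl2, 0 °C to rt
Reagents that add atoms: none
Why: DMAP-catalysed acylation of a secondary allylic alcohol; the (E)-geometry of the tiglate is the stable one and no stereocentre is formed.

Step 7
Reactants: 10 methyl (1S,4R)-3-iodo-1-methyl-4-(tigloyloxy)cyclohex-2-ene-1-carboxylate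
Product: 11 methyl (3R,5S,7aR)-3-ethenyl-3,5-dimethyl-2-oxo-2,3,5,6,7,7a-hexahydro-1-benzofuran-5-carboxylate
Conditions: Pd(OAc)2 (10 mol %), PPh3 (30 mol %), Ag2CO3, MeCN, 80 °C
Reagents that add atoms: none
Why: Intramolecular Mizoroki–Heck reaction (5-exo-trig onto the α-carbon, as in the oxindole-forming cyclizations of α,β-unsaturated 2-iodoanilides); the alkenyl–palladium bond at C10 adds syn across C9=C11 on the face held by the C1–O ester tether, which fixes the quaternary C9 (carbonyl C8 on the side of the C1 oxygen), and β-hydride elimination toward the C12 methyl leaves a vinyl group that cannot migrate.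

Step 8
Reactants: 11 vinyl lactone
Product: 13 methyl (3R,5S,7aR)-3-(2-hydroxyethyl)-3,5-dimethyl-2-oxo-2,3,5,6,7,7a-hexahydro-1-benzofuran-5-carboxylate, via B-alkyl-9-BBN adduct 12 (not isolated)
Conditions: 9-BBN, THF, 0 °C to rt; then 30% H2O2, aq. NaOAc, 0 °C
Reagents that add atoms: hydrogen peroxide, OO; 9-borabicyclo[3.3.1]nonane, B1C2CCCC1CCC2 (boron in 12 only)
Why: Anti-Markovnikov hydroboration–oxidation; 9-BBN takes the monosubstituted vinyl group and leaves the hindered trisubstituted C5=C10 alkene, and the buffered oxidation spares lactone and ester; no stereocentre is formed.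

Step 9
Reactants: 13 C12 alcohol
Product: 14 C12 tert-butyldiphenylsilyl ether of 13
Conditions: TBDPSCl, imidazole, DMF, rt
Reagents that add atoms: tert-butyl(chloro)diphenylsilane, CC(C)(C)[Si](Cl)(c1ccccc1)c1ccccc1
Why: Silylation of the primary alcohol; the robust TBDPS ether is chosen to survive MeLi, ylide and the hot acidic Claisen step.

Step 10
Reactants: 14 silyl ether lactone
Product: 15 methyl (1S,4R)-3-{(3R)-5-[(tert-butyldiphenylsilyl)oxy]-3-methyl-2-oxopentan-3-yl}-4-hydroxy-1-methylcyclohex-2-ene-1-carboxylate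
Conditions: MeLi (1.1 equiv), THF, −78 °C; AcOH quench at −78 °C
Reagents that add atoms: methyllithium, [Li]C
Why: Mono-addition of MeLi to a γ-lactone; the lithium hemiketal is stable at −78 °C and blocks a second addition, the lactone is more electrophilic than the neopentyl methyl ester, and the product (open hydroxy ketone in equilibrium with its five-membered hemiketal) frees the C1 hydroxyl and turns C8 into a methyl ketone.

Step 11
Reactants: 15 hydroxy methyl ketone
Product: 16 methyl (1S,4R)-3-{(3S)-5-[(tert-butyldiphenylsilyl)oxy]-2,3-dimethylpent-1-en-3-yl}-4-hydroxy-1-methylcyclohex-2-ene-1-carboxylate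
Conditions: Ph3PCH3Br, KOt-Bu, toluene, rt to 70 °C
Reagents that add atoms: methyltriphenylphosphonium bromide, C[P+](c1ccccc1)(c1ccccc1)c1ccccc1.[Br-]
Why: Wittig methylenation of the open ketone form with excess ylide (conditions used for hindered ketones); it gives the C7=C8 isopropenyl group, the quaternary ester has no α-hydrogen and the C9 geometry is unchanged (its descriptor changes from R to S by priority only).

Step 12
Reactants: 16 isopropenyl allylic alcohol
Product: 18 methyl (1S,2R)-3-{(3S)-5-[(tert-butyldiphenylsilyl)oxy]-2,3-dimethylpent-1-en-3-yl}-2-(2-ethoxy-2-oxoethyl)-1-methylcyclohex-3-ene-1-carboxylate, via mixed ketene acetal 17 (not isolated)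
Conditions: MeC(OEt)3, EtCO2H (cat.), 140 °C, removal of EtOH
Reagents that add atoms: triethyl orthoacetate, CC(OCC)(OCC)OCC
Why: Johnson–Claisen rearrangement; the [3,3] shift is suprafacial, so the new C5–C6 bond forms on the face that the C1 oxygen leaves (C5 = R, independent of C4), and the alkene moves regiospecifically to C1=C10.

Step 13
Reactants: 18 ethyl ester
Product: 19 2-[(1R,6S)-2-{(3S)-5-[(tert-butyldiphenylsilyl)oxy]-2,3-dimethylpent-1-en-3-yl}-6-(methoxycarbonyl)-6-methylcyclohex-2-en-1-yl]acetic acid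
Conditions: LiOH, THF/H2O, rt; then 1 M HCl to pH 3
Reagents that add atoms: lithium hydroxide, [Li+].[OH-]
Why: Selective saponification; the unhindered primary ethyl ester is hydrolysed while the methyl ester on the quaternary C4 is shielded, and no stereocentre is touched.

Step 14
Reactants: 19 C6 acetic acid
Product: 20 1,3-dioxoisoindolin-2-yl ester of 19
Conditions: N-hydroxyphthalimide, DIC, DMAP (cat.), CH2Cl2, rt
Reagents that add atoms: N-hydroxyphthalimide, O=C1N(O)C(=O)c2ccccc12
Why: Carbodiimide esterification to the redox-active ester, the electron acceptor for the decarboxylation.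

Step 15
Reactants: 20 redox-active ester
Product: 23 methyl (1S,5S,6R,8aR)-5-{2-[(tert-butyldiphenylsilyl)oxy]ethyl}-1,5,6-trimethyl-1,2,3,5,6,7,8,8a-octahydronaphthalene-1-carboxylate, via primary C6 radical 21 (not isolated), via tertiary C8 radical 22 (not isolated)
Conditions: [Ru(bpy)3](PF6)2 (2 mol %), Hantzsch ester (2 equiv), i-Pr2NEt, degassed CH2Cl2 (0.01 M), blue LEDs, rt
Reagents that add atoms: none
Why: Electron transfer from the photoreduced ruthenium bipyridyl complex to the N-acyloxyphthalimide releases phthalimide anion and CO2 and leaves the primary C6 radical 21, which adds to the terminal C7 of the isopropenyl group to give the tertiary C8 radical 22, and this takes a hydrogen atom from the Hantzsch ester. The closest known reaction types are the visible-light reductive decarboxylation of N-acyloxyphthalimides with radical C–C bond formation and the 6-endo cyclization of 5-substituted hex-5-enyl radicals. Ring B closes in the 6-endo-trig mode through a chair-like transition state in which ring A and the quaternary C9 hold C6 next to C7. The only new stereocentre, C8, is set in the hydrogen-atom transfer: in the ring B chair the C4–C5 bond and the C11 chain are equatorial and the C20 methyl is axial, so hydrogen should arrive axially on the face opposite C20 and leave C17 equatorial and cis to C20 (8R). The step needs 6-endo over 5-exo closure, cyclization before reduction, and no 1,2-shift of the C1=C10 vinyl unit; bonding at C8 would build two adjacent quaternary carbons in a five-membered ring, the slow hydrogen donor and the high dilution give the primary radical time to cyclize, and the shift would have to begin with attack on the fully substituted C10 next to C9.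

Step 16
Reactants: 23 bicyclic silyl ether
Product: 24 methyl (1S,5S,6R,8aR)-5-(2-hydroxyethyl)-1,5,6-trimethyl-1,2,3,5,6,7,8,8a-octahydronaphthalene-1-carboxylate
Conditions: TBAF, THF, rt
Reagents that add atoms: none
Why: Fluoride cleavage of the silyl ether; ester and alkene are inert.

Step 17
Reactants: 24 C12 alcohol
Product: 25 methyl (1S,5S,6R,8aR)-5-(2-iodoethyl)-1,5,6-trimethyl-1,2,3,5,6,7,8,8a-octahydronaphthalene-1-carboxylate
Conditions: I2, PPh3, imidazole, CH2Cl2, 0 °C
Reagents that add atoms: iodine, II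
Why: Appel-type iodination (SN2 on the alkoxyphosphonium salt) of an unhindered primary alcohol.

Step 18
Reactants: 26 but-2-yn-1-ol
Product: 27 tert-butyl(but-2-yn-1-yloxy)dimethylsilane
Conditions: TBSCl, imidazole, CH2Cl2, rt
Reagents that add atoms: tert-butyl(chloro)dimethylsilane, CC(C)(C)[Si](C)(C)Cl
Why: Silylation of the propargylic alcohol before hydrometalation.

Step 19
Reactants: 27 silyl ether of but-2-yn-1-ol
Product: 29 (E)-tert-butyl[(3-iodobut-2-en-1-yl)oxy]dimethylsilane, via alkenylzirconocene chloride 28 (not isolated)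
Conditions: Cp2Zr(H)Cl (2 equiv), THF, 50 °C; then I2, 0 °C
Reagents that add atoms: iodine, II
Why: Syn hydrozirconation; with excess hydride at 50 °C the regioisomers should equilibrate to zirconium on the methyl-bearing carbon, and iodinolysis with retention gives the (E)-iodide (iodine trans to the CH2O group).

Step 20
Reactants: 25 C12 iodide; 29 (E)-alkenyl iodide
Product: 31 methyl (1S,5S,6R,8aR)-5-{(3E)-5-[(tert-butyldimethylsilyl)oxy]-3-methylpent-3-en-1-yl}-1,5,6-trimethyl-1,2,3,5,6,7,8,8a-octahydronaphthalene-1-carboxylate, via alkylzinc iodide 30 (not isolated)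
Conditions: Zn dust, LiCl, THF, 40 °C; then 29, PdCl2(dppf) (5 mol %), THF, 50 °C
Reagents that add atoms: none
Why: Negishi coupling; zinc inserts into the primary C–I bond without touching the ester, and the palladium-catalysed sp3–sp2 coupling keeps the alkene geometry, so C13=C14 is E.

Step 21
Reactants: 31 allylic silyl ether
Product: 32 methyl (1S,5S,6R,8aR)-5-[(3E)-5-hydroxy-3-methylpent-3-en-1-yl]-1,5,6-trimethyl-1,2,3,5,6,7,8,8a-octahydronaphthalene-1-carboxylate
Conditions: TBAF, THF, 0 °C
Reagents that add atoms: none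
Why: Fluoride desilylation frees the allylic alcohol needed to direct the epoxidation.

Step 22
Reactants: 32 (E)-allylic alcohol
Product: 33 methyl (1S,5S,6R,8aR)-5-{2-[(2S,3S)-3-(hydroxymethyl)-2-methyloxiran-2-yl]ethyl}-1,5,6-trimethyl-1,2,3,5,6,7,8,8a-octahydronaphthalene-1-carboxylate
Conditions: Ti(OiPr)4 (10 mol %), L-(+)-diethyl tartrate (12 mol %), t-BuOOH, 4 Å MS, CH2Cl2, −20 °C
Reagents that add atoms: tert-butyl hydroperoxide, CC(C)(C)OO
Why: Sharpless asymmetric epoxidation; the titanium tartrate complex binds the allylic alcohol, L-(+)-tartrate delivers oxygen to the face that gives the (13S,14S)-epoxide from the (E)-alkene (as for geraniol), and the isolated C1=C10 alkene is not touched.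

**Compound list**

1 | (E)-1-(dimethylamino)-3-(tert-butyldimethylsilyloxy)buta-1,3-diene | CN(C)/C=C/C(=C)O[Si](C)(C)C(C)(C)C | starting material
2 | methacrolein | CC(=C)C=O | starting material
3 | (1S,2R)-2-(dimethylamino)-1-methyl-4-(tert-butyldimethylsilyloxy)cyclohex-3-ene-1-carbaldehyde | O=C[C@@]1(C)CCC(O[Si](C)(C)C(C)(C)C)=C[C@H]1N(C)C | intermediate
4 | (S)-1-methyl-4-oxocyclohex-2-ene-1-carbaldehyde | O=C[C@@]1(C)CCC(=O)C=C1 | intermediate
5 | (S)-1-methyl-4-oxocyclohex-2-ene-1-carboxylic acid | OC(=O)[C@@]1(C)CCC(=O)C=C1 | intermediate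
6 | methyl (S)-1-methyl-4-oxocyclohex-2-ene-1-carboxylate | COC(=O)[C@@]1(C)CCC(=O)C=C1 | intermediate
7 | methyl (S)-3-iodo-1-methyl-4-oxocyclohex-2-ene-1-carboxylate | COC(=O)[C@@]1(C)CCC(=O)C(I)=C1 | intermediate
8 | methyl (1S,4R)-4-hydroxy-3-iodo-1-methylcyclohex-2-ene-1-carboxylate | COC(=O)[C@@]1(C)CC[C@@H](O)C(I)=C1 | intermediate
9 | tigloyl chloride, (E)-2-methylbut-2-enoyl chloride | C/C=C(\C)C(Cl)=O | starting material
10 | methyl (1S,4R)-3-iodo-1-methyl-4-{[(E)-2-methylbut-2-enoyl]oxy}cyclohex-2-ene-1-carboxylate | COC(=O)[C@@]1(C)CC[C@@H](OC(=O)/C(C)=C/C)C(I)=C1 | intermediate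
11 | methyl (3R,5S,7aR)-3-ethenyl-3,5-dimethyl-2-oxo-2,3,5,6,7,7a-hexahydro-1-benzofuran-5-carboxylate | COC(=O)[C@@]1(C)CC[C@H]2OC(=O)[C@](C)(C=C)C2=C1 | intermediate
12 | B-alkyl-9-BBN adduct of 11 (boron on C12) | COC(=O)[C@@]1(C)CC[C@H]2OC(=O)[C@](C)(CCB3C4CCCC3CCC4)C2=C1 | intermediate
13 | methyl (3R,5S,7aR)-3-(2-hydroxyethyl)-3,5-dimethyl-2-oxo-2,3,5,6,7,7a-hexahydro-1-benzofuran-5-carboxylate | COC(=O)[C@@]1(C)CC[C@H]2OC(=O)[C@](C)(CCO)C2=C1 | intermediate
14 | methyl (3R,5S,7aR)-3-{2-[(tert-butyldiphenylsilyl)oxy]ethyl}-3,5-dimethyl-2-oxo-2,3,5,6,7,7a-hexahydro-1-benzofuran-5-carboxylate | COC(=O)[C@@]1(C)CC[C@H]2OC(=O)[C@](C)(CCO[Si](c3ccccc3)(c3ccccc3)C(C)(C)C)C2=C1 | intermediate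
15 | methyl (1S,4R)-3-{(3R)-5-[(tert-butyldiphenylsilyl)oxy]-3-methyl-2-oxopentan-3-yl}-4-hydroxy-1-methylcyclohex-2-ene-1-carboxylate (open form of the hemiketal) | COC(=O)[C@@]1(C)CC[C@@H](O)C([C@@](C)(CCO[Si](c2ccccc2)(c2ccccc2)C(C)(C)C)C(C)=O)=C1 | intermediate
16 | methyl (1S,4R)-3-{(3S)-5-[(tert-butyldiphenylsilyl)oxy]-2,3-dimethylpent-1-en-3-yl}-4-hydroxy-1-methylcyclohex-2-ene-1-carboxylate | COC(=O)[C@@]1(C)CC[C@@H](O)C([C@@](C)(CCO[Si](c2ccccc2)(c2ccccc2)C(C)(C)C)C(C)=C)=C1 | intermediate
17 | 1-ethoxyvinyl ether (mixed ketene acetal) of 16 | COC(=O)[C@@]1(C)CC[C@@H](OC(=C)OCC)C([C@@](C)(CCO[Si](c2ccccc2)(c2ccccc2)C(C)(C)C)C(C)=C)=C1 | intermediate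
18 | methyl (1S,2R)-3-{(3S)-5-[(tert-butyldiphenylsilyl)oxy]-2,3-dimethylpent-1-en-3-yl}-2-(2-ethoxy-2-oxoethyl)-1-methylcyclohex-3-ene-1-carboxylate | COC(=O)[C@@]1(C)CCC=C([C@H]1CC(=O)OCC)[C@@](C)(CCO[Si](c2ccccc2)(c2ccccc2)C(C)(C)C)C(C)=C | intermediate
19 | 2-[(1R,6S)-2-{(3S)-5-[(tert-butyldiphenylsilyl)oxy]-2,3-dimethylpent-1-en-3-yl}-6-(methoxycarbonyl)-6-methylcyclohex-2-en-1-yl]acetic acid | COC(=O)[C@@]1(C)CCC=C([C@H]1CC(O)=O)[C@@](C)(CCO[Si](c2ccccc2)(c2ccccc2)C(C)(C)C)C(C)=C | intermediate
20 | 1,3-dioxoisoindolin-2-yl ester of 19 | COC(=O)[C@@]1(C)CCC=C([C@H]1CC(=O)ON2C(=O)c3ccccc3C2=O)[C@@](C)(CCO[Si](c2ccccc2)(c2ccccc2)C(C)(C)C)C(C)=C | intermediate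
21 | primary C6 radical from 20 | COC(=O)[C@@]1(C)CCC=C([C@H]1[CH2])[C@@](C)(CCO[Si](c2ccccc2)(c2ccccc2)C(C)(C)C)C(C)=C | intermediate
22 | tertiary C8 radical (ring B closed) | COC(=O)[C@@]1(C)CCC=C2[C@H]1CC[C](C)[C@]2(C)CCO[Si](c3ccccc3)(c3ccccc3)C(C)(C)C | intermediate
23 | methyl (1S,5S,6R,8aR)-5-{2-[(tert-butyldiphenylsilyl)oxy]ethyl}-1,5,6-trimethyl-1,2,3,5,6,7,8,8a-octahydronaphthalene-1-carboxylate | COC(=O)[C@@]1(C)CCC=C2[C@H]1CC[C@@H](C)[C@]2(C)CCO[Si](c3ccccc3)(c3ccccc3)C(C)(C)C | intermediate
24 | methyl (1S,5S,6R,8aR)-5-(2-hydroxyethyl)-1,5,6-trimethyl-1,2,3,5,6,7,8,8a-octahydronaphthalene-1-carboxylate | COC(=O)[C@@]1(C)CCC=C2[C@H]1CC[C@@H](C)[C@]2(C)CCO | intermediate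
25 | methyl (1S,5S,6R,8aR)-5-(2-iodoethyl)-1,5,6-trimethyl-1,2,3,5,6,7,8,8a-octahydronaphthalene-1-carboxylate | COC(=O)[C@@]1(C)CCC=C2[C@H]1CC[C@@H](C)[C@]2(C)CCI | intermediate
26 | but-2-yn-1-ol | CC#CCO | starting material
27 | tert-butyl(but-2-yn-1-yloxy)dimethylsilane | CC#CCO[Si](C)(C)C(C)(C)C | intermediate
28 | (E)-alkenylzirconocene chloride from 27 (zirconium on C3) | C/C(=C\CO[Si](C)(C)C(C)(C)C)[Zr](Cl)(C1C=CC=C1)C1C=CC=C1 | intermediate
29 | (E)-tert-butyl[(3-iodobut-2-en-1-yl)oxy]dimethylsilane | C/C(I)=C\CO[Si](C)(C)C(C)(C)C | intermediate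
30 | alkylzinc iodide from 25 (zinc on C12) | COC(=O)[C@@]1(C)CCC=C2[C@H]1CC[C@@H](C)[C@]2(C)CC[Zn]I | intermediate
31 | methyl (1S,5S,6R,8aR)-5-{(3E)-5-[(tert-butyldimethylsilyl)oxy]-3-methylpent-3-en-1-yl}-1,5,6-trimethyl-1,2,3,5,6,7,8,8a-octahydronaphthalene-1-carboxylate | COC(=O)[C@@]1(C)CCC=C2[C@H]1CC[C@@H](C)[C@]2(C)CC/C(C)=C/CO[Si](C)(C)C(C)(C)C | intermediate
32 | methyl (1S,5S,6R,8aR)-5-[(3E)-5-hydroxy-3-methylpent-3-en-1-yl]-1,5,6-trimethyl-1,2,3,5,6,7,8,8a-octahydronaphthalene-1-carboxylate | COC(=O)[C@@]1(C)CCC=C2[C@H]1CC[C@@H](C)[C@]2(C)CC/C(C)=C/CO | intermediate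
33 | methyl (1S,5S,6R,8aR)-5-{2-[(2S,3S)-3-(hydroxymethyl)-2-methyloxiran-2-yl]ethyl}-1,5,6-trimethyl-1,2,3,5,6,7,8,8a-octahydronaphthalene-1-carboxylate | COC(=O)[C@@]1(C)CCC=C2[C@H]1CC[C@@H](C)[C@]2(C)CC[C@]1(C)O[C@H]1CO | target

**Step count and risks**

Total step count: 22. Longest linear sequence: 20 steps (steps 1–17 and 20–22).

Steps most likely to fail:

Step 15. The primary C6 radical is homoallylic to C1=C10 and could close onto C10 and reopen (1,2-vinyl shift that enlarges ring A). It could also be reduced before it cyclizes, or hydrogen delivery at C8 could be poorly face-selective. The fallback closes the same bond by polar chemistry; it sets out from 16 and comes back at 23. O-Alkylation of 16 with Bu3SnCH2I (KH, THF) should give the stannylmethyl ether F1. Tin–lithium exchange (n-BuLi, THF, −78 °C) then triggers the Wittig–Still [2,3]-rearrangement, suprafacial from the C1 oxygen, to the C5 hydroxymethyl compound F2 with the C1=C10 alkene in place. Dess–Martin oxidation gives the C6 aldehyde F3. Me2AlCl (CH2Cl2, −78 °C) closes ring B by an intramolecular carbonyl-ene reaction of the aldehyde with the isopropenyl group (C6–C7 bond), giving the ring B homoallylic alcohol with an exocyclic C8=C17 methylene F4; the configuration at C6 is of no consequence. NaH, CS2 and MeI give the xanthate F5, and Barton–McCombie deoxygenation (Bu3SnH, AIBN, toluene, 80 °C, high stannane concentration) gives the exocyclic alkene F6. Hydrogen-atom-transfer hydrogenation of the 1,1-disubstituted alkene (Mn(dpm)3, PhSiH3, t-BuOOH, i-PrOH), which should place C17 equatorial, leads to 23.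

Step 7. The ester tether prefers its extended conformation, so the 5-exo insertion may be slow. Insertion at C11 (6-endo) or ionization of the allylic ester by zerovalent palladium could then compete. The fallback changes the tether; it sets out from 8 and comes back at 11. Acetal exchange of 8 with (E)-1,1-diethoxy-2-methylbut-2-ene (PPTS, toluene) should give the mixed ethyl acetal F7. The same 5-exo Heck cyclization (Pd(OAc)2, PPh3, Ag2CO3), now through a freely rotating acetal tether that cannot ionize as an allylic carboxylate, gives the cyclic ethyl acetal F8. CrO3/H2SO4 in acetone at 0 °C oxidizes the acetal carbon to the lactone 11.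

Step 12. At 140 °C under acid the hindered allylic orthoester may ionize and eliminate to a diene before the slow bond formation at C5, next to the quaternary C4, can occur. The fallback replaces the orthoester exchange by an ester-enolate rearrangement at low temperature; it sets out from 16 and comes back at 19, so that step 13 is not needed. Acetylation (Ac2O, DMAP, pyridine) gives the C1 acetate F9. LiN(iPr)2 and Me3SiCl (THF, −78 °C, then 60 °C) form the silyl ketene acetal, whose Ireland–Claisen rearrangement and aqueous work-up give the acid 19 directly.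

**Further compounds**

F1 | step 15 | tributylstannylmethyl ether of 16 (on the C1 oxygen) | COC(=O)[C@@]1(C)CC[C@@H](OC[Sn](CCCC)(CCCC)CCCC)C([C@@](C)(CCO[Si](c2ccccc2)(c2ccccc2)C(C)(C)C)C(C)=C)=C1
F2 | step 15 | C5 hydroxymethyl compound (C6 alcohol, C1=C10) | COC(=O)[C@@]1(C)CCC=C([C@H]1CO)[C@@](C)(CCO[Si](c2ccccc2)(c2ccccc2)C(C)(C)C)C(C)=C
F3 | step 15 | C6 aldehyde | COC(=O)[C@@]1(C)CCC=C([C@H]1C=O)[C@@](C)(CCO[Si](c2ccccc2)(c2ccccc2)C(C)(C)C)C(C)=C
F4 | step 15 | ring B ene product, C6 alcohol (either epimer) with exocyclic C8=C17 | COC(=O)[C@@]1(C)CCC=C2[C@H]1C(O)CC(=C)[C@]2(C)CCO[Si](c3ccccc3)(c3ccccc3)C(C)(C)C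
F5 | step 15 | S-methyl xanthate of F4 | COC(=O)[C@@]1(C)CCC=C2[C@H]1C(OC(=S)SC)CC(=C)[C@]2(C)CCO[Si](c3ccccc3)(c3ccccc3)C(C)(C)C
F6 | step 15 | deoxygenated bicycle with exocyclic C8=C17 | COC(=O)[C@@]1(C)CCC=C2[C@H]1CCC(=C)[C@]2(C)CCO[Si](c3ccccc3)(c3ccccc3)C(C)(C)C
F7 | step 7 | mixed ethyl acetal of 8 with (E)-2-methylbut-2-enal | COC(=O)[C@@]1(C)CC[C@@H](OC(OCC)/C(C)=C/C)C(I)=C1
F8 | step 7 | cyclic ethyl acetal (2-ethoxy analogue of lactone 11) | COC(=O)[C@@]1(C)CC[C@H]2OC(OCC)[C@](C)(C=C)C2=C1
F9 | step 12 | C1 acetate of 16 | COC(=O)[C@@]1(C)CC[C@@H](OC(C)=O)C([C@@](C)(CCO[Si](c2ccccc2)(c2ccccc2)C(C)(C)C)C(C)=C)=C1
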